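Locants C1–C14 and O9 are those of the target skeleton as defined in the first section; "lower face" of ring B means the face carrying 5‑H, 13‑OH and 14‑OH, "upper face" the one carrying C4, C10 and C1.

## The problem

The target is an angular tetracycle. Cyclohexene ring A (C1–C2–C3–C4–C5–C14), cyclopentane ring B (C5–C6–C7–C13–C14) and cyclohexenone ring D (C1–C12–C11–C10–C13–C14) all meet at the carbinol carbon C14, and the tetrahydrofuran ring C (C7–C8–O9–C10–C13) ties ring B to ring D through an enol ether oxygen. Five contiguous stereocentres have to be set: the all‑carbon quaternary C1 (geranyl), the cis tertiary alcohols C14 and C13, and the methines C5 and C7. On ring B the four ring substituents are on the upper face and the two hydrogens and two hydroxyls on the lower face. Only C1 needs absolute control. C14 follows from a ring closure that can only be cis, C13 from a tether, and C5 from the neighbouring alkoxide. C7 can be adjusted as long as C8 is a carbonyl carbon but is frozen once C8 is the carbinol. The molecule carries three trisubstituted alkenes in the prenyl and geranyl chains besides the ring A alkene (sensitive to acid and oxidants), a vinylogous ester that is also the enol ether of ring C, and β‑hydroxy carbonyl relationships (14‑OH to C4 and C12, 13‑OH to C8) that invite retro‑aldol cleavage or dehydration. The feature to exploit is that C6–C7–C8 is an acrylate unit lying between C5 and C13. With a temporary ketone at C4, C5 is the only enolisable carbon of ring A and C13 is a ketone in 1,4‑relation to C4, so one conjugate addition and one aldol closure build ring B. The same C4 ketone later becomes the C3=C4–CH3 unit, and a C10 methoxy group inherited from a quinone is the leaving group for ring C.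

## Retrosynthesis

**Ring C, O9–C10.** Target 21 is opened at the enol ether bond to triol 20, whose C8 carbinol displaces methanol from the C10 vinylogous methyl ester. The neighbouring cut C8–O9 (tertiary cation captured by a C10 enol) would need a free vinylogous acid beside the C11 prenyl group, which cyclises under the same acid. The chosen cut needs only catalytic acid and removes one ring. It requires C8 on the upper face of ring B.

**C8 methyl groups.** Triol 20 comes from methyl ester 18 by double methyl addition through methyl ketone 19. This replaces two C–C bonds by a group that an acrylate can deliver. The forward step must prefer the ester over the hindered C12 carbonyl and must not enolise C7.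

**C7 configuration.** Ester 18 (ester trans to 13‑OH) is traced to its epimer 17. The annulation is expected to place the ester cis to the C13 oxygen, and an equilibrium would hardly favour an ester on the concave upper face. C7 is therefore set under kinetic control, by protonation of the alkoxide enolate from the lower face. The step converges either epimer.

**C3=C4–CH3.** Ester 17 is taken back through enol triflate 16 to enone 14. Conjugate reduction gives enolate 15 with the double bond already at C3=C4, so the regiochemistry of the ring A alkene is not in question. The alternative, methyl addition to C4 followed by dehydration, would give alkene mixtures.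

**Ring B, C5–C6 and C7–C13 (key).** Tricycle 14 is cut into enone ketol 11 and methyl acrylate 12. Cutting C5–C14 or C13–C14 instead would break the ring fusion carbon that the aldol chemistry of the earlier steps builds for free. The precursor loses one ring, two C–C bonds and three stereocentres. The forward reaction needs a single site of enolisation and an aldol that outruns other fates of the ester enolate.

**Ring A, C2=C3 and C5–C14.** Enone ketol 11 comes from saturated ketol 10 by dehydrogenation, which can only occur towards C3 because C14 bears no hydrogen. Ketol 10 comes from trione 9 by aldol closure of the methyl ketone onto the C14 carbonyl. An ynone acceptor would give the enone directly, but as a double‑bond mixture of which only the Z isomer can cyclise. The saturated chain closes without a geometry question. The four‑atom tether on C1 forces a cis ring fusion, so C14 follows from C1.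

**C1–C2.** Trione 9 is cut into hydroxyquinone 7 and but‑3‑en‑2‑one 8. This conjugate addition creates the quaternary centre and is the only step that needs an external source of chirality.

**Ring D substituents.** Hydroxyquinone 7 comes from 5 and geranyl acetate 6 by C‑allylation at the only nucleophilic carbon. Hydroxyquinone 5 comes from dimethoxyquinone 4 by hydrolysis of the methoxy group that is not flanked by the prenyl group, which differentiates the two methoxy groups. Quinone 4 comes from arene 3, and 3 from 1,2,3,5‑tetramethoxybenzene 1 and prenyl bromide 2. All six ring D carbons and all four of its oxygens are thus bought as one benzene ring.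

## Roads not taken

**Alternative 1:** Ring A is cut at C5–C14 and made by a boat Ireland–Claisen rearrangement. The silyl ketene acetal of six‑membered lactone A2 would rearrange to cyclohexene acid A1, shifting the alkene to C3=C4.
- Merits: C5 and C14 are set together by a concerted transfer of chirality. The C3=C4–CH3 unit and the C6–C8 carbons (as a prenyl group on C5) are in place at once, with no enone, triflate or methylation detour. On ring A functionality and on the reliability of the C5/C14 relationship this road is better than the chosen one.
- Weak points: the lactone tether forces a boat transition state, here with the geranyl‑bearing quaternary C1 inside the tether and the allyl unit cis to it. A2 already needs C1 set and a stereodefined (E)‑trisubstituted allylic carbinol. After A1, rings B, C and D all remain, including a C7–C13 bond to an unactivated alkene and two further ring D carbons.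
- Comparison: the chosen plan brings ring D complete from an arene and closes ring B with three stereocentres in one step from a seven‑step intermediate.

**Alternative 2:** Ring D is cut at C10–C11. The C11 enolate of keto lactone A4 would attack the lactone carbonyl, and acid would dehydrate the hemiketal to the acetonide A3 of the target. Removal of the acetonide gives 21.
- Merits: every stereocentre is in place before the last C–C bond, the enol ether regiochemistry is fixed because O9 already sits on C10, and no organometallic has to choose between an ester and a vinylogous ester. This endgame is cleaner than steps 11–13 of the chosen route.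
- Weak points: the acylation joins a carbonyl on the fully substituted C13 to a carbon next to the neopentylic C12 ketone. A di‑tertiary diol must be protected and released. Above all, A4 is a cis‑fused tricycle with five stereocentres and a quaternary C1 bearing two different chains, so the hard part is moved, not solved.
- Comparison: the chosen plan offers a much shorter approach to the ring system and tertiary alcohols that arise from the C–C bond formations themselves.

**Alternative 3:** Rings B and C are cut together at C7–C13 and O9–C10. The γ‑dienolate of bicyclic epoxide A6 would open the epoxide at C7, the C8 alkoxide would then displace methoxide at C10, and the product would be 13‑deoxy tetracycle A5. Hydroxylation at C13 would then be needed to reach 21.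
- Merits: C7 is set stereospecifically by inversion, with no epimer question; on this point it is better than the chosen plan. The carbinol oxygen arrives with the epoxide, two rings form in one flask, and ring A already has its final alkene.
- Weak points: a single epoxide must be made selectively beside three other trisubstituted alkenes or carried from the start. The substitution occurs at a secondary carbon next to a fully substituted one. The cis diol, the hardest feature, is left to a late γ‑oxidation of a dienolate at a ring‑fusion methine, with regiochemical and facial risk.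
- Comparison: the chosen plan obtains both tertiary alcohols from aldol reactions and needs no late oxidation. It pays with the C7 correction (step 11) and a five‑step endgame.

Key step: step 8

Remark on the chemistry: the ring‑closing aldol is taken to run through a lithium‑bridged transition state, so annulation product 14 is drawn with its ester cis to the C13 hydroxyl; step 11 then sets C7 and would converge the other epimer as well, since both give the same enolate.

## Route

Step 1
Reactants: 1 1,2,3,5‑tetramethoxybenzene; 2 prenyl bromide (1‑bromo‑3‑methylbut‑2‑ene)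
Product: 3 1,2,3,5‑tetramethoxy‑4‑(3‑methylbut‑2‑en‑1‑yl)benzene
Conditions: n‑BuLi, TMEDA, THF, 0 °C; CuBr·SMe2, −78 °C; then 2, −78 → 0 °C
Reagents that add atoms: none
Why: Directed ortho‑lithiation occurs between two methoxy groups (the two free positions of 1 are equivalent). The arylcopper couples with the allylic bromide at its primary carbon (copper‑mediated allylic substitution), so the prenyl group is not transposed.

Step 2
Reactants: 3 1,2,3,5‑tetramethoxy‑4‑(3‑methylbut‑2‑en‑1‑yl)benzene
Product: 4 2,6‑dimethoxy‑3‑(3‑methylbut‑2‑en‑1‑yl)‑1,4‑benzoquinone
Conditions: (NH4)2Ce(NO3)6, MeCN/H2O, 0 °C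
Reagents that add atoms: water, O
Why: Oxidative demethylation of the only para pair of methoxy groups gives the p‑quinone. The oxidation is brief and cold and should spare the trisubstituted alkene.

Step 3
Reactants: 4 2,6‑dimethoxy‑3‑(3‑methylbut‑2‑en‑1‑yl)‑1,4‑benzoquinone
Product: 5 2‑hydroxy‑6‑methoxy‑5‑(3‑methylbut‑2‑en‑1‑yl)‑1,4‑benzoquinone
Conditions: NaOH (aq, 1 M), THF, 0 °C; then HCl (aq)
Reagents that add atoms: sodium hydroxide, [Na+].[OH-]
Why: Vinylogous ester hydrolysis by addition–elimination should occur at the methoxy carbon next to the ring C–H, which is less hindered and lacks the α‑alkyl group. The hydroxyquinone anion formed resists a second hydrolysis.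

Step 4
Reactants: 5 2‑hydroxy‑6‑methoxy‑5‑(3‑methylbut‑2‑en‑1‑yl)‑1,4‑benzoquinone; 6 geranyl acetate
Product: 7 2‑[(2E)‑3,7‑dimethylocta‑2,6‑dien‑1‑yl]‑3‑hydroxy‑5‑methoxy‑6‑(3‑methylbut‑2‑en‑1‑yl)‑1,4‑benzoquinone
Conditions: Pd(PPh3)4 (5 mol %), Et3N, THF, 50 °C
Reagents that add atoms: none
Why: In this Tsuji–Trost allylation the vinylogous acid acts as a soft carbon nucleophile, as cyclic 1,3‑diones do. Attack at the less substituted allyl terminus gives the linear (E) product, and any O‑allyl isomer re‑ionises and drains to the C‑allyl compound.

Step 5
Reactants: 7 geranyl prenyl hydroxyquinone; 8 but‑3‑en‑2‑one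
Product: 9 (6R)‑6‑[(2E)‑3,7‑dimethylocta‑2,6‑dien‑1‑yl]‑3‑methoxy‑2‑(3‑methylbut‑2‑en‑1‑yl)‑6‑(3‑oxobutyl)cyclohex‑2‑ene‑1,4,5‑trione
Conditions: quinine‑ or quinidine‑derived bifunctional squaramide (10 mol %, pseudoenantiomer that gives the required C1 configuration), CH2Cl2, −20 °C
Reagents that add atoms: none
Why: Proposed new method: the quinuclidine nitrogen deprotonates the acidic hydroxyquinone to a tight ion pair held at its O13/O14 edge while the squaramide N–H groups activate the enone, so that C1, the central carbon of the enolised 1,3‑dicarbonyl unit, should add to the enone from one face and create the quaternary centre; the two flanks of C1 differ (vinylogous ester side against vicinal dicarbonyl side), which gives the catalyst something to distinguish, and the closest known reaction type is the cinchona‑catalysed enantioselective Michael addition of 2‑substituted cyclic β‑dicarbonyl compounds and of 2‑hydroxy‑1,4‑naphthoquinone to enones.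

Step 6
Reactants: 9 trione
Product: 10 (4aR,8aS)‑8a‑geranyl‑4a‑hydroxy‑3‑methoxy‑2‑prenyl‑4a,5,8,8a‑tetrahydronaphthalene‑1,4,6(7H)‑trione (cis‑fused ketol; C5–C14 bond formed)
Conditions: proline (30 mol %, enantiomer matched to trione 9), DMF, 20 °C
Reagents that add atoms: none
Why: In this Hajos–Parrish‑type enamine aldol the methyl ketone closes onto C14, a vicinal‑dione carbonyl far more electrophilic than the hindered vinylogous ester carbonyl C12. The four‑atom tether on C1 can reach C14 from one face only, so the ring fusion is cis and 14‑OH is cis to geranyl. The ketol should not dehydrate under these conditions.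

Step 7
Reactants: 10 saturated ketol
Product: 11 (4aR,8aR)‑8a‑geranyl‑4a‑hydroxy‑3‑methoxy‑2‑prenyl‑4a,8a‑dihydronaphthalene‑1,4,6(5H)‑trione (enone ketol)
Conditions: IBX (2‑iodoxybenzoic acid), 4‑methoxypyridine N‑oxide, DMSO, 25 °C
Reagents that add atoms: none
Why: IBX dehydrogenates the ketone through its enol. Only C2–C3 can be desaturated because C14 carries no hydrogen, and the room‑temperature variant should spare the alkenes and the ketol.

Step 8
Reactants: 11 enone ketol; 12 methyl acrylate
Product: 14 tricyclic diol ester (rings A/B/D; ester cis to 13‑OH), via conjugate adduct 13 (not isolated)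
Conditions: LiN(SiMe3)2 (2.1 equiv), THF, −78 °C; 12 (1.2 equiv), −78 → −40 °C; AcOH, −78 °C
Reagents that add atoms: none
Why: Two equivalents of base give the C14 lithium alkoxide and then the C5 enolate of the C4 enone, the only α‑carbon bearing hydrogen because C3 is vinylic and C1 quaternary; this enolate adds to the acrylate (C5–C6) and the ester enolate so formed attacks the C13 ketone (C7–C13), the known tandem Michael addition–intramolecular aldol annulation of ketone enolates with acrylates. Ring B closes in the 5‑(enolexo)‑exo‑trig mode. C5 is set by approach of the acrylate anti to the C14 alkoxide, as in alkylations of cyclic β‑alkoxide enolates, which is the face carrying C13; an adduct formed on the other face cannot close, and C5 stays epimerisable. C13 is set by the tether: C7 can reach the ketone only from the face on which C5 sits, so the new hydroxyl is cis to 14‑OH. C7 is set by the lithium bridge between enolate and ketone oxygens in the closed transition state, which places the ester cis to the C13 oxygen; step 11 corrects this centre. The step needs deprotonation at C5 and not at the doubly allylic CH2 on C11 (γ to the C13 ketone), which the higher kinetic acidity of the ketone α‑position and delivery of the base by the neighbouring alkoxide should secure. It also needs aldol closure and not a second conjugate addition of the ester enolate to C2, which is favoured because C2 is neopentylic while the C13 ketone is held within reach for a five‑membered closure. The C14 oxygen must remain an oxide throughout, since as such it cannot leave by β‑elimination from the C5 enolate.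

Step 9
Reactants: 14 tricyclic diol ester
Product: 16 enol triflate (C3=C4–OTf), via lithium enolate 15 (not isolated)
Conditions: LiBH(s‑Bu)3 (1.1 equiv), THF, −78 °C; PhNTf2, −78 → 0 °C
Reagents that add atoms: N‑phenylbis(trifluoromethanesulfonimide), O=S(=O)(N(c1ccccc1)S(=O)(=O)C(F)(F)F)C(F)(F)F
Why: The bulky borohydride reduces β‑unsubstituted cyclohexenones in the conjugate sense, also when the β‑carbon adjoins a quaternary centre. The enolate is formed regiospecifically at C3=C4 and is trapped as the triflate. The ester, the hindered C12 carbonyl and the tertiary hydroxyls should not react at −78 °C.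

Step 10
Reactants: 16 enol triflate
Product: 17 C4‑methyl alkene ester (C3=C4–CH3; ester cis to 13‑OH)
Conditions: MeZnCl (3 equiv), Pd(PPh3)4 (5 mol %), THF, 50 °C
Reagents that add atoms: methylzinc chloride, C[Zn]Cl
Why: Negishi coupling of an alkenyl triflate with a methylzinc reagent; the conditions are close to neutral and tolerate the ester, the vinylogous ester and the free tertiary alcohols.

Step 11
Reactants: 17 C4‑methyl alkene ester
Product: 18 C7 epimer of 17 (ester trans to 13‑OH and cis to C10; 7‑H on the lower face)
Conditions: LiN(i‑Pr)2 (3.3 equiv), THF, −78 → −30 °C; then AcOH in THF, −78 °C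
Reagents that add atoms: none
Why: The dialkoxide ester enolate is of the Fráter–Seebach type: the β‑oxide cannot be eliminated and blocks retro‑aldol cleavage. The electrophile, here a proton, enters from the open convex lower face, so the ester should end on the upper face. Either C7 epimer gives the same enolate.

Step 12
Reactants: 18 upper‑face ester
Product: 20 triol (C7 2‑hydroxypropan‑2‑yl), via methyl ketone 19 (not isolated)
Conditions: MeLi (6 equiv), CeCl3 (6 equiv), THF, −78 → −20 °C; then H2O
Reagents that add atoms: methyllithium, [Li]C
Why: The organocerium reagent adds twice to the ester and is too weakly basic to enolise C7 in ester or ketone. The C12 carbonyl is a vinylogous ester flanked by the quaternary C1 and the substituted C11 and should react more slowly. If the C8 alkoxide already displaces methoxide at C10 on warming, this step and the next merge.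

Step 13
Reactants: 20 triol
Product: 21 target CNP0323114.1
Conditions: camphorsulfonic acid (10 mol %), 4 Å molecular sieves, CH2Cl2, 20 °C
Reagents that add atoms: none
Why: Acid‑catalysed vinylogous transetherification: the C8 hydroxyl adds 5‑exo‑trig to the activated C10 and methanol is lost. Only the upper‑face carbinol can reach C10, and the mild acid should leave the prenyl and geranyl alkenes and the tertiary alcohols untouched.

## Compound list

1 | 1,2,3,5‑tetramethoxybenzene | COc1cc(OC)c(OC)c(OC)c1 | starting material
2 | prenyl bromide (1‑bromo‑3‑methylbut‑2‑ene) | CC(C)=CCBr | starting material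
3 | 1,2,3,5‑tetramethoxy‑4‑(3‑methylbut‑2‑en‑1‑yl)benzene | COc1cc(OC)c(OC)c(OC)c1CC=C(C)C | intermediate
4 | 2,6‑dimethoxy‑3‑(3‑methylbut‑2‑en‑1‑yl)‑1,4‑benzoquinone | COC1=C(CC=C(C)C)C(=O)C=C(OC)C1=O | intermediate
5 | 2‑hydroxy‑6‑methoxy‑5‑(3‑methylbut‑2‑en‑1‑yl)‑1,4‑benzoquinone | OC1=CC(=O)C(CC=C(C)C)=C(OC)C1=O | intermediate
6 | geranyl acetate, (2E)‑3,7‑dimethylocta‑2,6‑dien‑1‑yl acetate | CC(C)=CCC/C(C)=C/COC(C)=O | starting material
7 | 2‑[(2E)‑3,7‑dimethylocta‑2,6‑dien‑1‑yl]‑3‑hydroxy‑5‑methoxy‑6‑(3‑methylbut‑2‑en‑1‑yl)‑1,4‑benzoquinone | CC(C)=CCC/C(C)=C/CC1=C(O)C(=O)C(OC)=C(CC=C(C)C)C1=O | intermediate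
8 | but‑3‑en‑2‑one | CC(=O)C=C | starting material
9 | (6R)‑6‑geranyl‑3‑methoxy‑2‑prenyl‑6‑(3‑oxobutyl)cyclohex‑2‑ene‑1,4,5‑trione (C1 quaternary centre set) | CC(C)=CCC/C(C)=C/C[C@@]1(CCC(C)=O)C(=O)C(=O)C(OC)=C(CC=C(C)C)C1=O | intermediate
10 | (4aR,8aS)‑8a‑geranyl‑4a‑hydroxy‑3‑methoxy‑2‑prenyl‑4a,5,8,8a‑tetrahydronaphthalene‑1,4,6(7H)‑trione, cis‑fused ketol, 14‑OH cis to geranyl | CC(C)=CCC/C(C)=C/C[C@]12CCC(=O)C[C@]2(O)C(=O)C(OC)=C(CC=C(C)C)C1=O | intermediate
11 | (4aR,8aR)‑8a‑geranyl‑4a‑hydroxy‑3‑methoxy‑2‑prenyl‑4a,8a‑dihydronaphthalene‑1,4,6(5H)‑trione, enone ketol (rings A and D; C2=C3–C4=O, C13 ketone) | CC(C)=CCC/C(C)=C/C[C@]12C=CC(=O)C[C@]2(O)C(=O)C(OC)=C(CC=C(C)C)C1=O | intermediate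
12 | methyl acrylate | C=CC(=O)OC | starting material
13 | conjugate adduct: 11 with a 3‑methoxy‑3‑oxopropyl chain on C5, trans to 14‑OH; present in the flask as lithium ester enolate and C14 alkoxide, written as the neutral keto ester | CC(C)=CCC/C(C)=C/C[C@]12C=CC(=O)[C@H](CCC(=O)OC)[C@]2(O)C(=O)C(OC)=C(CC=C(C)C)C1=O | intermediate (not isolated)
14 | tricyclic diol ester (rings A, B, D): C2=C3–C4=O enone, C7–CO2Me cis to 13‑OH, 5‑H, 13‑OH and 14‑OH on the lower face of ring B, C10–OMe vinylogous ester, C1 as in 11 | CC(C)=CCC/C(C)=C/C[C@]12C=CC(=O)[C@@H]3C[C@@H](C(=O)OC)[C@](O)(C(OC)=C(CC=C(C)C)C1=O)[C@@]32O | intermediate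
15 | lithium C3=C4 enolate formed from 14 by conjugate reduction | CC(C)=CCC/C(C)=C/C[C@]12CC=C([O-])[C@@H]3C[C@@H](C(=O)OC)[C@](O)(C(OC)=C(CC=C(C)C)C1=O)[C@@]32O.[Li+] | intermediate (not isolated)
16 | enol triflate: as 14 with C2H2 and C3=C4–OSO2CF3 | CC(C)=CCC/C(C)=C/C[C@]12CC=C(OS(=O)(=O)C(F)(F)F)[C@@H]3C[C@@H](C(=O)OC)[C@](O)(C(OC)=C(CC=C(C)C)C1=O)[C@@]32O | intermediate
17 | C4‑methyl alkene ester: C3=C4–CH3, ester cis to 13‑OH | CC(C)=CCC/C(C)=C/C[C@]12CC=C(C)[C@@H]3C[C@@H](C(=O)OC)[C@](O)(C(OC)=C(CC=C(C)C)C1=O)[C@@]32O | intermediate
18 | C7 epimer of 17: ester on the upper face (trans to 13‑OH, cis to C10), all‑cis array | CC(C)=CCC/C(C)=C/C[C@]12CC=C(C)[C@@H]3C[C@H](C(=O)OC)[C@](O)(C(OC)=C(CC=C(C)C)C1=O)[C@@]32O | intermediate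
19 | C8 methyl ketone (acetyl on C7, upper face) | CC(C)=CCC/C(C)=C/C[C@]12CC=C(C)[C@@H]3C[C@H](C(C)=O)[C@](O)(C(OC)=C(CC=C(C)C)C1=O)[C@@]32O | intermediate (not isolated)
20 | triol: 2‑hydroxypropan‑2‑yl on C7 (upper face), 13‑OH, 14‑OH, C10–OMe | CC(C)=CCC/C(C)=C/C[C@]12CC=C(C)[C@@H]3C[C@H](C(C)(C)O)[C@](O)(C(OC)=C(CC=C(C)C)C1=O)[C@@]32O | intermediate
21 | CNP0323114.1, tetracyclic diol enol ether | CC(C)=CCC/C(C)=C/C[C@]12CC=C(C)[C@@H]3C[C@@H]4C(C)(C)OC(=C(CC=C(C)C)C1=O)[C@]4(O)[C@@]32O | target

## Step count and risk

Total: 13 steps. Longest linear sequence: 13 steps, from 1 (compounds 2, 6, 8 and 12 enter as bought).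

**Step 5 (proposed new method).** The hydroxyquinone anion is strongly stabilised and ambident, and its two faces differ only through remote groups. Low enantioselectivity, sluggish C‑addition or reversible O‑addition are the likely failures. The fallback sets out from 7. Triethylamine‑catalysed addition to 8, the classical addition of cyclic 2‑alkyl‑1,3‑dione enols to this enone, gives 9 together with its enantiomer ent‑9 F1. Steps 6 and 7 with racemic proline carry the pair on to 10 with ent‑10 F2 and to 11 with ent‑11 F3. Preparative chromatography on a chiral stationary phase removes F3, and the route is rejoined at 11.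

**Step 8 (key step).** The ester enolate may be lost before it reaches C13, by proton transfer from a C5–H, by a second conjugate addition to C2 or by oligomerisation of the acrylate. Conjugate addition on the alkoxide face would also leave a chain that cannot close. The fallback sets out from the open keto ester 13, or from its C5 epimer 5‑epi‑13 F4, recovered after the cold quench. LiN(i‑Pr)2 (3.3 equiv) in THF at −78 → −20 °C forms the C14 alkoxide, the C4=C5 dienolate and the ester enolate. With C5 trigonal both epimers are one species, and the enone is no longer an acceptor. The ester enolate then closes onto C13 in a separate aldol step, and protonation at C5 from the convex face on work‑up returns the route to 14.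

**Step 11.** Enolisation may be slow because 7‑H of 17 sits on the concave face, the facial preference in the protonation may be insufficient, and the C14 alkoxide may attack the lower‑face ester before deprotonation. The fallback sets out from 17 and replaces protonation by hydrogen delivery. The same enolate is trapped with PhSeBr to give the C7 phenylselenide F5. H2O2 with pyridine eliminates the selenoxide towards C6, the only side with hydrogen, to give the C6=C7 unsaturated ester F6. Hydrogenation with [Rh(nbd)(dppb)]BF4, directed by the allylic 13‑OH, adds hydrogen from the lower face and returns the route to 18. Isolated trisubstituted alkenes react slowly with this cationic catalyst.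

**Step 12.** Competing addition to the C12 carbonyl, or slow addition to the ester now on the concave face with partial stop at ketone 19, are the likely failures. The fallback sets out from 18. MeNH(OMe)·HCl and i‑PrMgCl at −20 °C give the Weinreb amide F7. MeMgBr at 0 °C gives ketone 19, now isolated. One equivalent of MeCeCl2 at −78 °C, where a ketone reacts far faster than the deactivated C12 carbonyl, gives 20.

**Step 4.** O‑allylation that does not drain to carbon, double allylation at C1, or oxidation of zerovalent palladium by the quinone are the likely failures. The fallback sets out from 3 and gives up the regiocontrol. A second ortho‑lithiation, copper transmetalation and geranyl bromide give 1‑geranyl‑2,3,4,6‑tetramethoxy‑5‑prenylbenzene F8. (NH4)2Ce(NO3)6 gives 3‑geranyl‑2,6‑dimethoxy‑5‑prenyl‑1,4‑benzoquinone F9. Sodium hydroxide hydrolyses either methoxy group, giving 7 and its regioisomer 5‑geranyl‑2‑hydroxy‑6‑methoxy‑3‑prenyl‑1,4‑benzoquinone F10, which are separated by chromatography; the route is rejoined at 7.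

## Further compounds

F1 | step 5 | ent‑9, (6S)‑trione | CC(C)=CCC/C(C)=C/C[C@]1(CCC(C)=O)C(=O)C(=O)C(OC)=C(CC=C(C)C)C1=O
F2 | step 5 | ent‑10, (4aS,8aR) saturated ketol | CC(C)=CCC/C(C)=C/C[C@@]12CCC(=O)C[C@@]2(O)C(=O)C(OC)=C(CC=C(C)C)C1=O
F3 | step 5 | ent‑11, (4aS,8aS) enone ketol | CC(C)=CCC/C(C)=C/C[C@@]12C=CC(=O)C[C@@]2(O)C(=O)C(OC)=C(CC=C(C)C)C1=O
F4 | step 8 | 5‑epi‑13, conjugate adduct with the ester chain cis to 14‑OH | CC(C)=CCC/C(C)=C/C[C@]12C=CC(=O)[C@@H](CCC(=O)OC)[C@]2(O)C(=O)C(OC)=C(CC=C(C)C)C1=O
F5 | step 11 | C7 phenylselenide of 17 (SePh on the lower face, ester on the upper face) | CC(C)=CCC/C(C)=C/C[C@]12CC=C(C)[C@@H]3C[C@]([Se]c4ccccc4)(C(=O)OC)[C@](O)(C(OC)=C(CC=C(C)C)C1=O)[C@@]32O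
F6 | step 11 | C6=C7 unsaturated ester | CC(C)=CCC/C(C)=C/C[C@]12CC=C(C)[C@@H]3C=C(C(=O)OC)[C@](O)(C(OC)=C(CC=C(C)C)C1=O)[C@@]32O
F7 | step 12 | N‑methoxy‑N‑methyl amide of 18 | CC(C)=CCC/C(C)=C/C[C@]12CC=C(C)[C@@H]3C[C@H](C(=O)N(C)OC)[C@](O)(C(OC)=C(CC=C(C)C)C1=O)[C@@]32O
F8 | step 4 | 1‑geranyl‑2,3,4,6‑tetramethoxy‑5‑prenylbenzene | COc1c(CC=C(C)C)c(OC)c(OC)c(OC)c1C/C=C(C)/CCC=C(C)C
F9 | step 4 | 3‑geranyl‑2,6‑dimethoxy‑5‑prenyl‑1,4‑benzoquinone | COC1=C(CC=C(C)C)C(=O)C(C/C=C(C)/CCC=C(C)C)=C(OC)C1=O
F10 | step 4 | 5‑geranyl‑2‑hydroxy‑6‑methoxy‑3‑prenyl‑1,4‑benzoquinone (regioisomer of 7) | OC1=C(CC=C(C)C)C(=O)C(C/C=C(C)/CCC=C(C)C)=C(OC)C1=O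
A1 | alternative 1 | ring A acid from the Ireland–Claisen rearrangement | CC(C)=CCC/C(C)=C/C[C@@]1(C(=O)OC)CC=C(C)[C@H](CC=C(C)C)[C@]1(OCOC)C(O)=O
A2 | alternative 1 | six‑membered lactone precursor with the (E)‑alkenyl group on C3 (C14 epimer immaterial, one drawn) | CC(C)=CCC/C(C)=C/C[C@@]1(C(=O)OC)C[C@@H](/C(C)=C/CC=C(C)C)OC(=O)[C@@H]1OCOC
A3 | alternative 2 | acetonide of the target | CC(C)=CCC/C(C)=C/C[C@]12CC=C(C)[C@@H]3C[C@@H]4C(C)(C)OC(=C(CC=C(C)C)C1=O)[C@]4(O5)[C@@]32OC5(C)C
A4 | alternative 2 | keto lactone precursor (rings A, B, C; 5‑methylhex‑4‑enoyl group on C1) | CC(C)=CCC/C(C)=C/C[C@@]1(C(=O)CCC=C(C)C)CC=C(C)[C@@H]2C[C@@H]3C(C)(C)OC(=O)[C@]3(O4)[C@]12OC4(C)C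
A5 | alternative 3 | 13‑deoxy tetracycle | CC(C)=CCC/C(C)=C/C[C@]12CC=C(C)[C@@H]3C[C@@H]4C(C)(C)OC(=C(CC=C(C)C)C1=O)[C@@H]4[C@@]32O
A6 | alternative 3 | bicyclic epoxide precursor (rings A and D; 3,3‑dimethyloxiranylmethyl on C5) | CC(C)=CCC/C(C)=C/C[C@]12CC=C(C)[C@H](C[C@@H]3OC3(C)C)[C@]2(O)CC(OC)=C(CC=C(C)C)C1=O
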